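Ring C of the (2S)-flavanone is cut at C3–C4 and O1–C2. The unit O1–C8a–C4a–C4 is treated as a latent α-methoxy o-quinone methide, and C2–C3 with its phenyl group as styrene. One chiral-acid-controlled hetero-[4+2] cycloaddition closes ring C, forms both bonds and sets C2; the C4 methoxy group is later unmasked to the ketone. The heterodiene precursor is a fully substituted salicylaldehyde, 3-allyl-4,6-bis(benzyloxy)-2-hydroxy-5-methoxybenzaldehyde. Its allyl group blocks the nucleophilic carbon that becomes C8, is a spectator in the cycloaddition, and becomes the prenyl group by a final cross-metathesis, so the flavanone never meets a strong base.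

Key step: step 8

Remarks on the chemistry:
- The target is read as (2S)-5,7-dihydroxy-6-methoxy-8-prenylflavanone with C2 as its only stereocentre; (2S,4S) in the cycloadduct is the 2,4-cis isomer. Flavanone numbering (O1, C2, C3, C4, C4a, C5–C8, C8a) is used throughout.
- The salicylaldehyde and 4-methoxyflavan skeletons of the key step are kept; the only change is the allyl spectator on the future C8.
- The antipode of the chiral acid that leads to 2S cannot be predicted with certainty; the route is written for that antipode, and a first run would show which it is.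

Step 1
Reactants: 1 methyl 3,5-dihydroxy-4-methoxybenzoate
Product: 2 methyl 3,5-bis(benzyloxy)-4-methoxybenzoate
Conditions: BnBr (2.4 equiv), K2CO3 (3 equiv), DMF, 60 °C
Reagents that add atoms: benzyl bromide, BrCc1ccccc1
Why: Williamson ether synthesis on the two equivalent phenols, with the ester and the methyl ether inert to carbonate base.

Step 2
Reactants: 2 methyl 3,5-bis(benzyloxy)-4-methoxybenzoate
Product: 3 [3,5-bis(benzyloxy)-4-methoxyphenyl]methanol
Conditions: LiAlH4, THF, 0 °C to rt; Fieser work-up
Reagents that add atoms: none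
Why: Hydride reduction of the aryl ester to the primary benzylic alcohol, which leaves benzyl and methyl aryl ethers untouched.

Step 3
Reactants: 3 [3,5-bis(benzyloxy)-4-methoxyphenyl]methanol
Product: 4 3,5-bis(benzyloxy)-4-methoxybenzaldehyde
Conditions: TEMPO (10 mol%), PhI(OAc)2 (1.1 equiv), CH2Cl2, rt
Reagents that add atoms: none
Why: Oxoammonium-mediated (TEMPO) oxidation of a primary benzylic alcohol, which stops cleanly at the aldehyde.

Step 4
Reactants: 4 3,5-bis(benzyloxy)-4-methoxybenzaldehyde
Product: 6 3,5-bis(benzyloxy)-4-methoxyphenol, via aryl formate 5 (not isolated)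
Conditions: mCPBA (1.3 equiv), CH2Cl2, 0 °C to rt; NaHCO3 wash; then Et3N (0.1 equiv), MeOH, rt
Reagents that add atoms: mCPBA, OOC(=O)c1cccc(Cl)c1
Why: Baeyer–Villiger (Dakin-type) oxidation in which the trioxygenated aryl group migrates in preference to hydrogen, followed by mild methanolysis of the labile aryl formate.

Step 5
Reactants: 6 3,5-bis(benzyloxy)-4-methoxyphenol; 7 allyl bromide
Product: 8 5-(allyloxy)-1,3-bis(benzyloxy)-2-methoxybenzene
Conditions: K2CO3 (2 equiv), acetone, reflux
Reagents that add atoms: allyl bromide (7), C=CCBr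
Why: Williamson O-allylation of the single free phenol.

Step 6
Reactants: 8 5-(allyloxy)-1,3-bis(benzyloxy)-2-methoxybenzene
Product: 9 2-allyl-3,5-bis(benzyloxy)-4-methoxyphenol
Conditions: PhNEt2, 190 °C, argon
Reagents that add atoms: none
Why: Aromatic Claisen rearrangement; the two ortho positions are equivalent and the para position carries the methoxy group, so [3,3] shift and tautomerisation can give only one allylphenol.

Step 7
Reactants: 9 2-allyl-3,5-bis(benzyloxy)-4-methoxyphenol
Product: 10 3-allyl-4,6-bis(benzyloxy)-2-hydroxy-5-methoxybenzaldehyde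
Conditions: MgCl2 (2 equiv), Et3N (4 equiv), (CH2O)n (6 equiv), THF, reflux; 1 M HCl work-up
Reagents that add atoms: paraformaldehyde (formaldehyde), C=O
Why: Magnesium phenoxide directed ortho-formylation (Casnati–Skattebøl type) at the only unsubstituted ring carbon, the hydroxymethyl intermediate being oxidised in the flask by a second formaldehyde.

Step 8
Reactants: 10 3-allyl-4,6-bis(benzyloxy)-2-hydroxy-5-methoxybenzaldehyde; 11 styrene; 12 trimethyl orthoformate
Product: 15 (2S,4S)-8-allyl-5,7-bis(benzyloxy)-4,6-dimethoxyflavan, via dimethyl acetal 13 (not isolated), via α-methoxy o-quinone methide 14 (not isolated)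
Conditions: HC(OMe)3 (1.5 equiv), IDPi acid HN[P(=NSO2CF3)(O2Ar*)]2 (O2Ar* = 3,3'-bis[3,5-bis(trifluoromethyl)phenyl]-1,1'-binaphthalene-2,2'-diolate; 5 mol%, used as whichever enantiomer delivers 2S), 5 Å MS, CH2Cl2, rt, 1 h; then styrene (5 equiv), −40 to −20 °C; Et3N quench at −40 °C
Reagents that add atoms: styrene (11), C=Cc1ccccc1; trimethyl orthoformate (12), COC(OC)OC
Why: Proposed new method: the acid exchanges the aldehyde with HC(OMe)3 to acetal 13 and ionises it to the phenol-conjugated oxocarbenium ion, the O-protonated form of o-quinone methide 14, which stays hydrogen-bonded and ion-paired to the confined chiral anion; the CH2 terminus of styrene then bonds to C4 and the developing benzylic cation at C2 collapses onto the phenol oxygen in an asynchronous inverse-demand hetero-[4+2] addition. The closest known reaction types are the achiral acid-promoted union of salicylaldehydes, orthoformates and alkenes to 4-alkoxychromans and chiral phosphoric acid controlled [4+2] cycloadditions of o-quinone methides with more nucleophilic alkenes; enantiocontrol with styrene itself is the unproven part. Ring C is closed by intermolecular [4+2] annulation, C3–C4 first and O1–C2 second, the second bond by six-membered capture of the cation within the ion pair. C2 is set by the chiral anion, which shields one face of the planar heterodiene and fixes the approach of the styrene phenyl group (acid antipode chosen for 2S), and C4 should follow as 2,4-cis from the endo-like approach but is erased in step 10. The step needs regiocontrol, secured by polarity (nucleophilic CH2 to electrophilic C4, benzylic carbon to O1), chemoselectivity for styrene over the C8 allyl group, secured by the far lower nucleophilicity of a monosubstituted alkyl alkene, and freedom from Friedel–Crafts self-condensation, secured by the fully substituted ring A. The C5 and C7 benzyloxy groups make ionisation easy but temper the electrophile, hence the strong acid, the excess of styrene and the cold amine quench that also guards C2 against cycloreversion.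

Step 9
Reactants: 15 (2S,4S)-8-allyl-5,7-bis(benzyloxy)-4,6-dimethoxyflavan
Product: 16 (2S)-8-allyl-5,7-bis(benzyloxy)-6-methoxyflavan-4-ol (both C4 epimers)
Conditions: 0.1 M HCl, THF/H2O (3:1), high dilution, 0 °C to rt; NaHCO3 quench
Reagents that add atoms: water, O
Why: SN1 solvolysis of a benzylic methyl ether that is ortho and para to three ring oxygens (O1, C5–O, C7–O), the cation being captured by the large excess of water; the C4 configuration is irrelevant and C2 lies outside the ionising system.

Step 10
Reactants: 16 (2S)-8-allyl-5,7-bis(benzyloxy)-6-methoxyflavan-4-ol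
Product: 17 (2S)-8-allyl-5,7-bis(benzyloxy)-6-methoxyflavan-4-one
Conditions: Dess–Martin periodinane (1.3 equiv), pyridine, CH2Cl2, 0 °C to rt
Reagents that add atoms: none
Why: Dess–Martin oxidation of the secondary benzylic alcohol under buffered, non-enolising conditions, so that both C4 epimers converge on one ketone and C2 stays untouched.

Step 11
Reactants: 17 (2S)-8-allyl-5,7-bis(benzyloxy)-6-methoxyflavan-4-one
Product: 18 (2S)-8-allyl-5,7-dihydroxy-6-methoxyflavan-4-one
Conditions: BCl3 (5 equiv), C6HMe5 (6 equiv), CH2Cl2, −78 °C; CHCl3/MeOH quench at −78 °C, aqueous work-up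
Reagents that add atoms: none
Why: Lewis acid cleavage of aryl benzyl ethers with pentamethylbenzene as a non-basic benzyl cation trap (Friedel–Crafts capture); the C5 ether is activated by chelation to the C4 carbonyl, and at −78 °C the methyl ether, the terminal alkene and the C2–O1 bond should not react.

Step 12
Reactants: 18 (2S)-8-allyl-5,7-dihydroxy-6-methoxyflavan-4-one; 19 2-methylbut-2-ene
Product: 20 Agrandol, (2S)-5,7-dihydroxy-6-methoxy-8-(3-methylbut-2-en-1-yl)flavan-4-one
Conditions: second-generation Grubbs catalyst RuCl2(=CHPh)(PCy3)(H2IMes) (5 mol%), 2-methylbut-2-ene/CH2Cl2 (1:2), 40 °C, sealed tube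
Reagents that add atoms: 2-methylbut-2-ene (19), CC=C(C)C
Why: Olefin cross-metathesis of the terminal allyl group with an excess of the trisubstituted alkene transfers the isopropylidene unit and releases propene; the neutral conditions tolerate free phenols and the ketone and cannot touch C2.

Compound list
1 | methyl 3,5-dihydroxy-4-methoxybenzoate | COC(=O)c1cc(O)c(OC)c(O)c1 | starting material
2 | methyl 3,5-bis(benzyloxy)-4-methoxybenzoate | COC(=O)c1cc(OCc2ccccc2)c(OC)c(OCc2ccccc2)c1 | intermediate
3 | [3,5-bis(benzyloxy)-4-methoxyphenyl]methanol | OCc1cc(OCc2ccccc2)c(OC)c(OCc2ccccc2)c1 | intermediate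
4 | 3,5-bis(benzyloxy)-4-methoxybenzaldehyde | O=Cc1cc(OCc2ccccc2)c(OC)c(OCc2ccccc2)c1 | intermediate
5 | 3,5-bis(benzyloxy)-4-methoxyphenyl formate | O=COc1cc(OCc2ccccc2)c(OC)c(OCc2ccccc2)c1 | intermediate (not isolated)
6 | 3,5-bis(benzyloxy)-4-methoxyphenol | Oc1cc(OCc2ccccc2)c(OC)c(OCc2ccccc2)c1 | intermediate
7 | allyl bromide (3-bromoprop-1-ene) | C=CCBr | starting material
8 | 5-(allyloxy)-1,3-bis(benzyloxy)-2-methoxybenzene | C=CCOc1cc(OCc2ccccc2)c(OC)c(OCc2ccccc2)c1 | intermediate
9 | 2-allyl-3,5-bis(benzyloxy)-4-methoxyphenol | C=CCc1c(O)cc(OCc2ccccc2)c(OC)c1OCc1ccccc1 | intermediate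
10 | 3-allyl-4,6-bis(benzyloxy)-2-hydroxy-5-methoxybenzaldehyde | O=Cc1c(O)c(CC=C)c(OCc2ccccc2)c(OC)c1OCc1ccccc1 | intermediate (key-step precursor)
11 | styrene | C=Cc1ccccc1 | starting material
12 | trimethyl orthoformate | COC(OC)OC | starting material
13 | 2-allyl-3,5-bis(benzyloxy)-6-(dimethoxymethyl)-4-methoxyphenol (dimethyl acetal of 10) | COC(OC)c1c(O)c(CC=C)c(OCc2ccccc2)c(OC)c1OCc1ccccc1 | intermediate (not isolated)
14 | 2-allyl-3,5-bis(benzyloxy)-4-methoxy-6-(methoxymethylidene)cyclohexa-2,4-dien-1-one (α-methoxy o-quinone methide, present as its O-protonated ion pair with the acid anion) | COC=C1C(=O)C(CC=C)=C(OCc2ccccc2)C(OC)=C1OCc1ccccc1 | intermediate (not isolated)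
15 | (2S,4S)-8-allyl-5,7-bis(benzyloxy)-4,6-dimethoxyflavan (2,4-cis) | CO[C@H]1C[C@@H](c2ccccc2)Oc2c(CC=C)c(OCc3ccccc3)c(OC)c(OCc3ccccc3)c12 | intermediate (key-step product)
16 | (2S)-8-allyl-5,7-bis(benzyloxy)-6-methoxyflavan-4-ol (both C4 epimers) | OC1C[C@@H](c2ccccc2)Oc2c(CC=C)c(OCc3ccccc3)c(OC)c(OCc3ccccc3)c12 | intermediate
17 | (2S)-8-allyl-5,7-bis(benzyloxy)-6-methoxyflavan-4-one | O=C1C[C@@H](c2ccccc2)Oc2c(CC=C)c(OCc3ccccc3)c(OC)c(OCc3ccccc3)c12 | intermediate
18 | (2S)-8-allyl-5,7-dihydroxy-6-methoxyflavan-4-one | O=C1C[C@@H](c2ccccc2)Oc2c(CC=C)c(O)c(OC)c(O)c12 | intermediate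
19 | 2-methylbut-2-ene | CC=C(C)C | starting material
20 | Agrandol, (2S)-5,7-dihydroxy-6-methoxy-8-(3-methylbut-2-en-1-yl)flavan-4-one | COc1c(O)c(CC=C(C)C)c2c(c1O)C(=O)C[C@@H](c1ccccc1)O2 | target

Total step count: 12. Longest linear sequence: 12 steps (1 to 20).

Steps most likely to fail

Step 8 (the proposed method). The strongly stabilised cation may add styrene too slowly, the anion may give incomplete facial control, or C2 may erode through reversible ionisation of the C2–O1 bond. The fallback uses known chemistry, sets out from 10 and returns at 17. Methylmagnesium bromide (2.2 equiv, THF, 0 °C) adds to the aldehyde to give 2-allyl-3,5-bis(benzyloxy)-6-(1-hydroxyethyl)-4-methoxyphenol F1. Oxidation with activated MnO2 gives 1-[3-allyl-4,6-bis(benzyloxy)-2-hydroxy-5-methoxyphenyl]ethan-1-one F2. Heating with N,N-dimethylformamide dimethyl acetal gives the enaminone (E)-1-[3-allyl-4,6-bis(benzyloxy)-2-hydroxy-5-methoxyphenyl]-3-(dimethylamino)prop-2-en-1-one F3, which closes with HCl in CH2Cl2 to 8-allyl-5,7-bis(benzyloxy)-6-methoxy-4H-chromen-4-one F4. Rhodium-catalysed asymmetric 1,4-addition of phenylboronic acid then installs the phenyl group at C2 and should give 17 directly. The conditions would be [Rh(OH)(cod)]2 with the antipode of 6,6'-dimethoxy-2,2'-bis[bis(3,4,5-trifluorophenyl)phosphino]biphenyl that gives 2S, in toluene/H2O.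

Step 11. Boron chelation may cleave the C6 methyl ether alongside the benzyl ethers, HCl may add to the allyl group, or Lewis-acid opening of ring C may erode C2. The fallback removes the benzyl groups by hydrogenolysis, which requires leaving C8 unsubstituted until the end; it sets out from 6 and returns at 20.
- Formylation as in step 7 gives 2,4-bis(benzyloxy)-6-hydroxy-3-methoxybenzaldehyde F5.
- The conditions of step 8 convert it into (2S,4S)-5,7-bis(benzyloxy)-4,6-dimethoxyflavan F8. This passes through 3,5-bis(benzyloxy)-2-(dimethoxymethyl)-4-methoxyphenol F6 and 3,5-bis(benzyloxy)-4-methoxy-6-(methoxymethylidene)cyclohexa-2,4-dien-1-one F7. The unblocked C8 position is accepted here, with a larger excess of styrene.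
- The conditions of steps 9 and 10 give (2S)-5,7-bis(benzyloxy)-6-methoxyflavan-4-ol F9 and then (2S)-5,7-bis(benzyloxy)-6-methoxyflavan-4-one F10.
- Hydrogenolysis (H2, Pd/C, EtOAc, rt) gives (2S)-5,7-dihydroxy-6-methoxyflavan-4-one F11.
- Base-free O-alkylation of the non-chelated C7 hydroxyl (Pd(PPh3)4, tert-butyl 2-methylbut-3-en-2-yl carbonate, THF, 0 °C) gives (2S)-5-hydroxy-6-methoxy-7-[(2-methylbut-3-en-2-yl)oxy]flavan-4-one F12.
- Claisen rearrangement (toluene, 110 °C, optionally Eu(fod)3 as catalyst) can only go to C8, because C6 carries the methoxy group, and should give 20.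

Step 9. The C4 cation may lose H3 to form the flav-3-ene, which can then dimerise with further cation instead of being captured by water. The fallback replaces solvolysis and alcohol oxidation by one oxidative operation, from 15 directly to 17. DDQ (1.1 equiv) in CH2Cl2/pH 7 buffer at 0 °C abstracts hydride from C4–H. Water adds to the resulting O-methyl oxocarbenium ion, and the hemiketal collapses to the ketone. The C4–H bond, activated by the methoxy group and ring A, should react well before the allylic CH2 group. No new compound is made.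

Further compounds
F1 | step 8 | 2-allyl-3,5-bis(benzyloxy)-6-(1-hydroxyethyl)-4-methoxyphenol (racemic) | CC(O)c1c(O)c(CC=C)c(OCc2ccccc2)c(OC)c1OCc1ccccc1
F2 | step 8 | 1-[3-allyl-4,6-bis(benzyloxy)-2-hydroxy-5-methoxyphenyl]ethan-1-one | CC(=O)c1c(O)c(CC=C)c(OCc2ccccc2)c(OC)c1OCc1ccccc1
F3 | step 8 | (E)-1-[3-allyl-4,6-bis(benzyloxy)-2-hydroxy-5-methoxyphenyl]-3-(dimethylamino)prop-2-en-1-one | CN(C)/C=C/C(=O)c1c(O)c(CC=C)c(OCc2ccccc2)c(OC)c1OCc1ccccc1
F4 | step 8 | 8-allyl-5,7-bis(benzyloxy)-6-methoxy-4H-chromen-4-one | O=c1ccoc2c(CC=C)c(OCc3ccccc3)c(OC)c(OCc3ccccc3)c12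
F5 | step 11 | 2,4-bis(benzyloxy)-6-hydroxy-3-methoxybenzaldehyde | O=Cc1c(O)cc(OCc2ccccc2)c(OC)c1OCc1ccccc1
F6 | step 11 | 3,5-bis(benzyloxy)-2-(dimethoxymethyl)-4-methoxyphenol | COC(OC)c1c(O)cc(OCc2ccccc2)c(OC)c1OCc1ccccc1
F7 | step 11 | 3,5-bis(benzyloxy)-4-methoxy-6-(methoxymethylidene)cyclohexa-2,4-dien-1-one | COC=C1C(=O)C=C(OCc2ccccc2)C(OC)=C1OCc1ccccc1
F8 | step 11 | (2S,4S)-5,7-bis(benzyloxy)-4,6-dimethoxyflavan | CO[C@H]1C[C@@H](c2ccccc2)Oc2cc(OCc3ccccc3)c(OC)c(OCc3ccccc3)c12
F9 | step 11 | (2S)-5,7-bis(benzyloxy)-6-methoxyflavan-4-ol (both C4 epimers) | OC1C[C@@H](c2ccccc2)Oc2cc(OCc3ccccc3)c(OC)c(OCc3ccccc3)c12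
F10 | step 11 | (2S)-5,7-bis(benzyloxy)-6-methoxyflavan-4-one | O=C1C[C@@H](c2ccccc2)Oc2cc(OCc3ccccc3)c(OC)c(OCc3ccccc3)c12
F11 | step 11 | (2S)-5,7-dihydroxy-6-methoxyflavan-4-one | O=C1C[C@@H](c2ccccc2)Oc2cc(O)c(OC)c(O)c12
F12 | step 11 | (2S)-5-hydroxy-6-methoxy-7-[(2-methylbut-3-en-2-yl)oxy]flavan-4-one | O=C1C[C@@H](c2ccccc2)Oc2cc(OC(C)(C)C=C)c(OC)c(O)c12
F0 | step 9 | none | none
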